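I count the reagent first.

| setting | south-west | south | flask |
|---|---|---|---|
| substrate | 0.067 M (fed, over 30 s) | 0.15 M (fed, over 30 s) | 0.10 M (fed, over 30 s) |
| solid reagent | 0.080 M | 0.080 M | 0.0800 M |
| remark | run made earlier | run made earlier |  |
| time |  |  | 20 h |

| run | time / h | target / % | side product / % | substrate / % |
|---|---|---|---|---|
| south-west | 1.00 | 65.5 | 34.0 | 0 |
| south-west | 1.33 | 65.6 | 34.6 | 0 |
| south-west | 2.00 | 66.8 | 34.3 | 0.1 |
| south-west | 3.00 | 65.4 | 32.7 | 2.0 |
| south-west | 5.00 | 66.3 | 33.7 | 0 |
| south-west | 8.00 | 67.1 | 34.0 | 1.5 |
| south-west | 12.0 | 67.1 | 32.3 | 0 |
| south | 1.50 | 34.5 | 18.0 | 48.5 |
| south | 3.00 | 32.6 | 18.8 | 47.6 |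
| south | 5.00 | 31.5 | 17.8 | 48.0 |
| south | 6.00 | 33.9 | 15.8 | 48.9 |
| south | 8.00 | 35.2 | 17.9 | 45.2 |
| south | 10.0 | 33.0 | 17.9 | 49.4 |
| south | 12.0 | 34.7 | 17.7 | 47.2 |

(standard deviation of a reading: 1 percentage point)

- given per volume of solution although it is solid: solid reagent
- the earlier runs were read with a standard deviation of 1 percentage point
- steps that have been proposed: substrate + partner -> intermediate; intermediate -> target; 2 partner -> self-condensation product; intermediate -> side product; solid reagent <-> partner
- at the start none of the solid reagent is in solution
- the reaction counts as stopped when no species that holds the substrate changes by six tenths of a point or more over the second half of the time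

- which holds at 20 h: what has brought the reaction to rest, or that it has not come to rest (for what has run out or reacted, a solid counts together with what of it has only dissolved) (all of the substrate has reacted / the partner has run out first / it is still moving)
- the target standing at 20 h, as a percentage of the substrate charged
- the side product standing at 20 h, as a percentage of the substrate charged
- amount of target if the flask were left three thousand times as long, in percent of the substrate charged

The solid reagent dissolves to partner, the partner takes substrate to intermediate, and the intermediate goes on to target or side product. I carry one quantity, the usable share f: substrate turned into products per solid reagent charged, read where substrate stays over. The south run is such a run: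

c(used) = 0.15 M × mean share in target and side product = 0.0770 M

f = c(used) / 0.080 M = 0.962

The crossing lies at c(substrate) = f × c(solid reagent). Below it I expect no substrate over, as the south-west run reads 0% substrate at 12.0 h; above it the reagent is the limiting reagent; this holds for the reagent charge of these runs.

Now the ladder of times. The dose takes 30 s. By 1.50 h the south run has substrate at 48.5%, and at 12.0 h it reads 47.2%, the same within the scatter. The asked 20 h lies far beyond that first reading, so I expect this flask to stand still long before then.

For the flask:

crossing = f × 0.0800 M = 0.0770 M, below the charge of 0.10 M

conversion = 77.0%

The south-west run, with 0.067 M substrate, gives a target share of the products (the selectivity) of s = 0.663. So I reckon 51.1% target and 25.9% side product, unchanged by waiting.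

The forecast says the partner has run out first, with 51.2% target, 26.2% side product and 51.2% in the long run, because “waiting longer changes nothing”; my own reckoning stands at 51.1% and 25.9%.

The flask gives 49.9% target and 25.5% side product at 20 h, 49.9% target for the long wait, and the outcome: the partner has run out first.

    substrate + partner → intermediate (k = 0.500 /M/s)
    intermediate → target (k = 0.00430 /s)
    2 partner → self-condensation product (k = 0.0320 /M/s)
    intermediate → side product (k = 0.00220 /s)
    solid reagent ⇌ partner, rate k5*(cs5 - [partner]) while solid is left; crystals form when [partner] > cs5 (solubility = 0.0560 M, k = 0.0640 /s)

At 20.0 h the flask holds 25% of its substrate charge, and the share of the charged partner still there, solid or dissolved, is 0%, on the side of the crossing where 0.0770 M lies below the substrate charge. A neighbour flask with 0.020 M solid reagent is reckoned by f at 80.8% substrate left and 12.8% target; it holds 80.5% substrate and 12.9% target.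

The runs were generated by integration for substances that don't exist; scatter was added.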